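## Retrosynthetic overview
1. Remove the acetonide from 8 to reach 7, then disconnect the C11–O(aryl) bond. This gives umbelliferone 5 and the primary C11 radical released by decarboxylation of the one-carbon-longer C12 acid 4, so carbon excision and ether formation happen in one event.
2. Acid 4 comes from oxidative scission of the lactone-conjugated C12=C13 alkene of 2, sparing the isolated C8=C17 methylene.
3. Compound 2 comes from andrographolide 1. Its C3, C4, C5, C9 and C10 centres, 3-OH, 19-CH2OH and exocyclic methylene match those of 8 centre by centre.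
4. Ring order: no carbocycle is built. Rings A and B arrive in 1 and the coumarin rings in 5. Only a temporary 1,3-dioxane is closed (step 1) and opened again (step 3).

Assumption: operations carried through in one flask without isolation count as one step, and labdane numbering (C1–C20 of andrographolide) is used for all terpenoid positions.

## Route

Step 1
Reactants: 1 andrographolide
Product: 2 3,19-O-isopropylideneandrographolide
Conditions: 2,2-dimethoxypropane (5 equiv), PPTS (0.1 equiv), toluene–DMSO 8:1, 80 °C, 1–2 h
Reagents that add atoms: 2,2-dimethoxypropane, COC(C)(C)OC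
Why: Acid-catalysed transketalisation closes the only possible six-membered 1,3-dioxane across the O3/O19 pair (O14 has no partner), touches no stereocentre, and masks the two hydroxyls that would otherwise bind to trivalent iodine in step 3 and fragment as alkoxyl radicals.

Step 2
Reactants: 2 3,19-O-isopropylideneandrographolide
Product: 4 3,19-O-isopropylidene-13,14,15,16-tetranor-ent-labd-8(17)-en-12-oic acid, via C12 aldehyde 3 (not isolated)
Conditions: KMnO4 (2.2 equiv, in portions), THF–H2O 3:1, −5 to 0 °C, 2 h; filter off MnO2; extract at pH 4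
Reagents that add atoms: KMnO4, [K+].[O-][Mn](=O)(=O)=O; water, O
Why: Permanganate oxidative alkene cleavage: MnO4− adds fastest to the electron-poor, lactone-conjugated C12=C13 bond, the hindered unactivated 8(17)-methylene (which classically survives permanganate side-chain degradation of labdanes) reacts far more slowly, aldehyde 3 is oxidised on as its hydrate, and no stereocentre is made or endangered because C11 is a CH2 and C9 is β to the carbonyl.

Step 3
Reactants: 4 3,19-O-isopropylidene-13,14,15,16-tetranor-ent-labd-8(17)-en-12-oic acid; 5 umbelliferone (7-hydroxy-2H-chromen-2-one)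
Product: 8 7-{[(1R,4aS,5R,6R,8aR)-6-hydroxy-5-(hydroxymethyl)-5,8a-dimethyl-2-methylidenedecahydronaphthalen-1-yl]methoxy}-2H-chromen-2-one, via acyloxybenziodoxolone 6 (not isolated), via acetonide ether 7 (not isolated)
Conditions: (a) 4 (1.0 equiv), 1-acetoxy-1,2-benziodoxol-3(1H)-one (1.1 equiv), toluene–CH2Cl2, 40 °C, evaporate twice (strips AcOH); (b) 5 (1.5 equiv), Cu(MeCN)4PF6 (20 mol %), 4,7-diphenyl-1,10-phenanthroline (30 mol %), Ir(ppy)2(dtbbpy)PF6 (1 mol %), 2-tert-butyl-1,1,3,3-tetramethylguanidine (BTMG, 1.6 equiv), degassed MeCN (0.05 M), 450 nm LEDs, rt, 6–12 h; (c) concentrate, AcOH–H2O 7:3, rt, 1 h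
Reagents that add atoms: 1-acetoxy-1,2-benziodoxol-3(1H)-one, CC(=O)OI1OC(=O)c2ccccc12 (its iodobenzoate part is carried only by 6)
Why: Proposed new method: decarboxylative C(sp3)–O(aryl) coupling of a free aliphatic acid, used as the limiting reagent, through a mono-acyloxybenziodoxolone; ligand exchange on trivalent iodine gives 6, the photoexcited iridium complex oxidises the phenanthroline-bound monovalent copper aryloxide of 5 to divalent copper, the reduced iridium complex passes one electron to 6 and breaks its I–O bond to give 2-iodobenzoate plus the acyloxyl radical, loss of CO2 gives the primary C11 radical, the divalent copper aryloxide captures it faster than its slow reversible 3-exo attack on C8=C17, and C–O reductive elimination from trivalent copper gives 7 and returns monovalent copper; the tethered iodobenzoate is the only dummy ligand so every molecule of 4 can become a radical, the cyclic iodane is too weak an oxidant to dearomatise the electron-poor phenol 5, and the low triplet energy of Ir(ppy)2(dtbbpy)PF6 avoids sensitised coumarin [2+2] reactions; no stereocentre is formed and C9 is untouched; the closest known reaction types are the copper/photoredox decarboxylative sp3 C–N coupling of iodomesitylene dicarboxylates and the copper/photoredox C–O coupling of N-hydroxyphthalimide esters with phenols; mild aqueous AcOH then hydrolyses the acetonide without moving the exocyclic alkene.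

## Compound list
1 | andrographolide, (3E,4S)-3-{2-[(1R,4aS,5R,6R,8aS)-6-hydroxy-5-(hydroxymethyl)-5,8a-dimethyl-2-methylidenedecahydronaphthalen-1-yl]ethylidene}-4-hydroxyoxolan-2-one | C=C1CC[C@@H]2[C@](C)(CO)[C@H](O)CC[C@@]2(C)[C@@H]1C/C=C3/C(=O)OC[C@H]3O | starting material
2 | 3,19-O-isopropylideneandrographolide (1,3-dioxane across O3/O19; 3R,4R,5S,9R,10S,12E,14S) | C=C1CC[C@@H]2[C@]3(C)COC(C)(C)O[C@@H]3CC[C@@]2(C)[C@@H]1C/C=C4/C(=O)OC[C@H]4O | intermediate
3 | 3,19-O-isopropylidene-13,14,15,16-tetranor-ent-labd-8(17)-en-12-al (C9–CH2–CHO; 3R,4R,5S,9R,10S) | C=C1CC[C@@H]2[C@]3(C)COC(C)(C)O[C@@H]3CC[C@@]2(C)[C@@H]1CC=O | intermediate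
4 | 3,19-O-isopropylidene-13,14,15,16-tetranor-ent-labd-8(17)-en-12-oic acid (C9–CH2–CO2H; 3R,4R,5S,9R,10S) | C=C1CC[C@@H]2[C@]3(C)COC(C)(C)O[C@@H]3CC[C@@]2(C)[C@@H]1CC(=O)O | intermediate
5 | umbelliferone (7-hydroxy-2H-chromen-2-one) | Oc1ccc2ccc(=O)oc2c1 | starting material
6 | 1-acyloxy-1,2-benziodoxol-3(1H)-one of acid 4 (carboxylate of 4 bound through O to the trivalent iodine) | C=C1CC[C@@H]2[C@]3(C)COC(C)(C)O[C@@H]3CC[C@@]2(C)[C@@H]1CC(=O)OI1OC(=O)c2ccccc12 | intermediate
7 | 3,19-O-isopropylidene derivative of 8 (C11–O–7-coumarinyl ether; 3R,4R,5S,9R,10R, same spatial arrangement as in 1) | C=C1CC[C@@H]2[C@]3(C)COC(C)(C)O[C@@H]3CC[C@@]2(C)[C@@H]1COc1ccc2ccc(=O)oc2c1 | intermediate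
8 | 7-{[(1R,4aS,5R,6R,8aR)-6-hydroxy-5-(hydroxymethyl)-5,8a-dimethyl-2-methylidenedecahydronaphthalen-1-yl]methoxy}-2H-chromen-2-one (CNP0149624.1) | C=C1CC[C@@H]2[C@](C)(CO)[C@H](O)CC[C@@]2(C)[C@@H]1COc1ccc2ccc(=O)oc2c1 | target

## Totals and risks
Total step count: 3 (three isolations; step 3 holds three telescoped operations).
Longest linear sequence: 3 steps, from 1.

**Step 3 (the proposed new method) is the most likely to fail.**
- The aryloxide of 5 may displace the carboxylate on iodine and be oxidised.
- The alkyl–copper species may undergo oxidative elimination (C9–H) to the 8(17),9(11)-diene.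
- 2-Iodobenzoate may compete as the O-ligand.
- The C11 radical may add to the coumarin C3=C4 bond or undergo a vinyl shift.

The fallback uses known chemistry and a polar C–O bond formation. It sets out from 4 and comes back at 7. Acid 4 is esterified with N-hydroxyphthalimide (DIC, cat. DMAP, CH2Cl2) to the N-(acyloxy)phthalimide F1. Copper-catalysed decarboxylative borylation (Cu(acac)2, B2pin2, LiOH·H2O, MgCl2, dioxane–DMF, rt) converts this to the C11 pinacol boronate F2. NaBO3·4H2O in THF–H2O then gives the C11 alcohol F3. A Mitsunobu reaction of F3 with 5 (PPh3, DIAD, THF, 0 °C to rt) makes the same C11–O bond by SN2 at the primary carbon and delivers 7. Compound 7 is deprotected as in step 3(c).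

**Step 2 is the second risk.** As oxidant equivalents rise, the 8(17)-methylene may begin to be attacked, or the reaction may stall at 3. The fallback sets out from 2 and comes back at 4.
- Permanganate is used only for the four-electron C=C scission (KMnO4 1.35 equiv, THF with little water, −10 °C), and aldehyde 3 is isolated.
- The last two-electron oxidation is handed to a different oxidant in a Pinnick oxidation (NaClO2, NaH2PO4, 2-methyl-2-butene, t-BuOH–H2O, rt). This leaves isolated alkenes alone once HOCl is scavenged.
- No compound outside the list is made.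

**Step 1 is the third risk.** Possible problems are acid-promoted loss of the allylic 14-OH to the 11,12-didehydro compound, a mixed ketal at O14, and poor solubility of 1. The fallback reverses the order of events. It sets out from 1 and comes back at 4.
- Unprotected 1 is cleaved first (KMnO4 2.2 equiv, THF–H2O, 0 °C) to the 3,19-dihydroxy-13,14,15,16-tetranor-ent-labd-8(17)-en-12-oic acid F4, which removes the sensitive hydroxybutenolide.
- The 1,3-diol of F4 is then ketalised with 2-methoxypropene and cat. PPTS in THF at 0 °C. Any labile ketal ester on the acid falls off on aqueous work-up, giving 4.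

## Further compounds
F1 | step 3 | N-(acyloxy)phthalimide (redox-active ester) of acid 4 | C=C1CC[C@@H]2[C@]3(C)COC(C)(C)O[C@@H]3CC[C@@]2(C)[C@@H]1CC(=O)ON1C(=O)c2ccccc2C1=O
F2 | step 3 | C11 pinacol boronate, 3,19-O-isopropylidene-12,13,14,15,16-pentanor-ent-labd-8(17)-en-11-yl-Bpin | C=C1CC[C@@H]2[C@]3(C)COC(C)(C)O[C@@H]3CC[C@@]2(C)[C@@H]1CB1OC(C)(C)C(C)(C)O1
F3 | step 3 | C11 alcohol, 3,19-O-isopropylidene-12,13,14,15,16-pentanor-ent-labd-8(17)-ene-3,11,19-triol | C=C1CC[C@@H]2[C@]3(C)COC(C)(C)O[C@@H]3CC[C@@]2(C)[C@@H]1CO
F0 | step 2 | none | none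
F4 | step 1 | 3,19-dihydroxy-13,14,15,16-tetranor-ent-labd-8(17)-en-12-oic acid | C=C1CC[C@@H]2[C@](C)(CO)[C@H](O)CC[C@@]2(C)[C@@H]1CC(=O)O
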